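**Assumption:** the SMILES cannot encode the biaryl axis. I target the natural Aspergillus series, (P) = (aS), the same axis as P‑orlandin and P‑kotanin. The mirror‑image catalyst in Step 6 would give the (M) form.

## Retrosynthetic overview
1. The axis is not set when the aryl–aryl bond is made. It is set by catalytic desymmetrisation of an achiral biaryl whose ring B is a σ‑symmetric 2‑arylorcinol.
2. Key step: enantiotopic‑group‑selective C–H bromination of ring B. The brominated flank becomes C4a'/O1', and the untouched phenol is the 7'‑OH of the target, so no late OH/OMe differentiation is needed.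
3. C–Br is converted to acetyl. Both pyranone rings are then closed together by a double O→C methoxycarbonyl transfer and lactonisation.
4. Both 4‑OMe groups come from acid‑catalysed vinylogous esterification, which ignores the phenol.
5. The achiral biaryl comes from a Negishi union of a 3,5‑dimethoxytoluene‑derived bromoacetophenone (ring A) and C2‑zincated orcinol bis‑MOM ether (ring B). Ring order: two purchased benzene rings, then both lactone rings at once.

**Stereo convention for 8–12:** look down the axis from ring A (the OMe ring) to ring B. Going from the ring‑A ortho carbon bearing the (future) O1 to the ring‑B ortho carbon bearing the (future) O1' (next to C–Br or C–acyl) is a clockwise quarter turn, torsion about +90°. This geometry never changes. Only the CIP label of 8 differs, because OMe outranks OH there.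

## Route

**Step 1**
Reactants: 1, 3,5‑dimethoxytoluene
Product: 2, 2‑bromo‑1,3‑dimethoxy‑5‑methylbenzene
Conditions: n‑BuLi, THF, 0 °C → rt; BrCH2CH2Br, –78 °C → rt
Reagents that add atoms: 1,2‑dibromoethane, BrCCBr
Why: Directed ortho‑metalation occurs only at the carbon between the two OMe groups, and the aryllithium abstracts Br+ from the dibromide.

**Step 2**
Reactants: 2
Product: 3, 1‑(3‑bromo‑2,4‑dimethoxy‑6‑methylphenyl)ethanone
Conditions: AcCl, SnCl4, CH2Cl2, –10 → 0 °C
Reagents that add atoms: acetyl chloride, CC(=O)Cl
Why: Friedel–Crafts acylation at one of the two equivalent free positions (ortho and para to OMe), with a mild Lewis acid at low temperature to avoid demethylation or Br migration, and the ketone stops a second acylation.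

**Step 3**
Reactants: 4, orcinol (5‑methylbenzene‑1,3‑diol)
Product: 5, 1,3‑bis(methoxymethoxy)‑5‑methylbenzene
Conditions: MOMCl, i‑Pr2NEt, CH2Cl2, 0 °C → rt
Reagents that add atoms: chloromethyl methyl ether, COCCl
Why: Simple phenol O‑alkylation that installs two strong, acid‑ and Lewis‑acid‑labile directing groups.

**Step 4**
Reactants: 5 and 3
Product: 6, 1‑[2,6‑dimethoxy‑2',6'‑bis(methoxymethoxy)‑4,4'‑dimethylbiphenyl‑3‑yl]ethanone (achiral)
Conditions: 5, n‑BuLi, THF, 0 °C; ZnCl2, 0 °C → rt; then 3, Pd2(dba)3 (2 mol %), RuPhos (8 mol %), THF, 65 °C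
Reagents that add atoms: none
Why: Directed metalation between the two OMOM groups and then Negishi coupling with a dialkylbiarylphosphine catalyst suited to tetra‑ortho biaryls, where the arylzinc tolerates the hindered methyl ketone and no stereo‑axis arises because ring B is symmetric.

**Step 5**
Reactants: 6
Product: 7, 1‑(2,2',6'‑trihydroxy‑6‑methoxy‑4,4'‑dimethylbiphenyl‑3‑yl)ethanone (achiral, with enantiotopic OH and C–H pairs on ring B)
Conditions: BCl3 (6 equiv), C6HMe5, CH2Cl2, –78 → 0 °C; MeOH quench
Reagents that add atoms: none
Why: BCl3 cleaves both MOM acetals and, by carbonyl chelation, only the OMe ortho to the acetyl, while the unchelated 6‑OMe (future 7‑OMe) survives and pentamethylbenzene traps the methoxymethyl cation.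

**Step 6 (key step)**
Reactants: 7
Product: 8, (M)/(aR)‑1‑(3'‑bromo‑2,2',6'‑trihydroxy‑6‑methoxy‑4,4'‑dimethylbiphenyl‑3‑yl)ethanone (geometry as in the convention above)
Conditions: TRIP (10 mol %, its enantiomer chosen for this atropisomer of 8), N‑bromophthalimide (1.15 equiv, slow addition), CH2Cl2/toluene, –60 °C
Reagents that add atoms: N‑bromophthalimide, O=C1N(Br)C(=O)c2ccccc12
Why: Chiral‑phosphoric‑acid‑catalysed atroposelective electrophilic bromination (a known reaction class for 2‑arylresorcinols, untested on this O/O'‑flanked substrate), in which the phosphate hydrogen‑bonds one enantiotopic phenol and activates the N–Br reagent while its 3,3'‑aryl walls distinguish the OMe flank from the flat H‑bonded OH···O=C(Me) flank of orthogonal ring A, thereby setting the axis; the slight excess of reagent over‑brominates the minor atropisomer to the achiral, separable 3',5'‑dibromide (kinetic‑resolution upgrade), and the push–pull ring A is far less nucleophilic.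
Note: the catalyst hand is confirmed on an analytical run by anomalous‑dispersion X‑ray of 8.

**Step 7**
Reactants: 8
Product: 9, (P)/(aS)‑3‑acetyl‑3'‑bromo‑6‑methoxy‑4,4'‑dimethylbiphenyl‑2,2',6'‑triyl tris(methyl carbonate)
Conditions: ClCO2Me, Et3N, DMAP (cat.), CH2Cl2, 0 °C → rt
Reagents that add atoms: methyl chloroformate, COC(=O)Cl
Why: DMAP‑catalysed O‑acylation that removes all acidic protons, makes the bromoarene less electron‑rich, raises the rotation barrier, and pre‑installs the two carbons that become C2 and C2' (the base is too weak to enolise the ketone).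

**Step 8**
Reactants: 9
Product: 10, (P)/(aS)‑3,3'‑diacetyl‑6‑methoxy‑4,4'‑dimethylbiphenyl‑2,2',6'‑triyl tris(methyl carbonate)
Conditions: Bu3SnC(OEt)=CH2, PdCl2(PPh3)2 (10 mol %), toluene, 90 °C; then 1 M HCl, THF, rt
Reagents that add atoms: tributyl(1‑ethoxyvinyl)stannane, CCOC(=C)[Sn](CCCC)(CCCC)CCCC; water, O
Why: Stille coupling with an acetyl‑anion equivalent under neutral conditions that spare the ketone and carbonates, followed by mild enol‑ether hydrolysis, with the tetra‑ortho, doubly buttressed axis expected to hold at 90 °C (ee checked by chiral HPLC).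

**Step 9**
Reactants: 10
Product: 11, (P)/(aS)‑4,4',7'‑trihydroxy‑7‑methoxy‑5,5'‑dimethyl‑8,8'‑bicoumarin
Conditions: LiHMDS (5 equiv), THF, –78 °C → rt; NaOMe, MeOH, rt; 2 M HCl
Reagents that add atoms: none
Why: Double Baker–Venkataraman‑type O→C methoxycarbonyl transfer (six‑membered transition state, the intramolecular form of the classical o‑hydroxyacetophenone/dialkyl carbonate 4‑hydroxycoumarin synthesis) followed by lactonisation, while methoxide removes the unreachable 7'‑carbonate as dimethyl carbonate and the low temperature protects the axis.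

**Step 10**
Reactants: 11
Product: 12, (P)/(aS)‑demethylkotanin (7'‑hydroxy‑4,4',7‑trimethoxy‑5,5'‑dimethyl‑8,8'‑bicoumarin)
Conditions: MeOH, conc. H2SO4 (10 % v/v), 3 Å MS, reflux
Reagents that add atoms: methanol, CO
Why: Acid‑catalysed vinylogous Fischer esterification (addition–elimination at C4) converts only the two vinylogous acids into the thermodynamically preferred 4‑methoxycoumarins, and a phenol cannot be etherified this way, so the 7'‑OH stays free.

## Compound list
SMILES cannot encode atropisomerism, so the axis is given in the name.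

| No. | Name | SMILES | Role |
|---|---|---|---|
| 1 | 3,5‑dimethoxytoluene | COc1cc(C)cc(OC)c1 | starting material |
| 2 | 2‑bromo‑1,3‑dimethoxy‑5‑methylbenzene | COc1cc(C)cc(OC)c1Br | intermediate |
| 3 | 1‑(3‑bromo‑2,4‑dimethoxy‑6‑methylphenyl)ethanone | CC(=O)c1c(C)cc(OC)c(Br)c1OC | intermediate |
| 4 | orcinol | Cc1cc(O)cc(O)c1 | starting material |
| 5 | 1,3‑bis(methoxymethoxy)‑5‑methylbenzene | COCOc1cc(C)cc(OCOC)c1 | intermediate |
| 6 | achiral bis‑MOM biaryl ketone | CC(=O)c1c(C)cc(OC)c(-c2c(OCOC)cc(C)cc2OCOC)c1OC | intermediate |
| 7 | achiral biaryl triol | CC(=O)c1c(C)cc(OC)c(-c2c(O)cc(C)cc2O)c1O | intermediate |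
| 8 | (M)/(aR)‑3'‑bromo triol | CC(=O)c1c(C)cc(OC)c(-c2c(O)cc(C)c(Br)c2O)c1O | intermediate |
| 9 | (P)/(aS)‑bromo tris(methyl carbonate) | CC(=O)c1c(C)cc(OC)c(-c2c(OC(=O)OC)cc(C)c(Br)c2OC(=O)OC)c1OC(=O)OC | intermediate |
| 10 | (P)/(aS)‑diacetyl tris(methyl carbonate) | CC(=O)c1c(C)cc(OC)c(-c2c(OC(=O)OC)cc(C)c(C(C)=O)c2OC(=O)OC)c1OC(=O)OC | intermediate |
| 11 | (P)/(aS)‑4,4',7'‑trihydroxy‑7‑methoxy‑5,5'‑dimethyl‑8,8'‑bicoumarin | COc1cc(C)c2c(O)cc(=O)oc2c1-c1c(O)cc(C)c2c(O)cc(=O)oc12 | intermediate |
| 12 | (P)/(aS)‑demethylkotanin | COc1cc(C)c2c(OC)cc(=O)oc2c1-c1c(O)cc(C)c2c(OC)cc(=O)oc12 | target |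

## Step count
- Total steps: 10
- Longest linear sequence: 9 (Steps 1, 2, 4–10). Step 3 is the side branch.

## Steps most likely to fail
1. **Step 6 (low ee, because both ring‑A flanks are oxygen).** Fallback: give up catalytic control.
   - Brominate 7 with NBS to give racemic 8.
   - Use (–)‑menthyl chloroformate in Step 7 and separate the diastereomeric tris(menthyl carbonates).
   - Carry the (P) isomer through Steps 8–9 unchanged, since menthyl carbonates transfer and lactonise in the same way.
   - Recycle the wrong isomer to achiral 7 by carbonate cleavage and hydrodebromination.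
2. **Step 8 (Stille at a C–Br flanked by Me and OCO2Me, or ee erosion at 90 °C).** Fallback: replace acetyl installation with Pd‑catalysed carbonylative coupling of 9 with potassium methyl malonate (CO, MgCl2, Et3N). This gives the ring‑B β‑keto ester directly. Ring B then closes by simple lactonisation while ring A still closes by carbonate transfer.
3. **Step 10 (addition at C4 slowed by the peri 5‑methyl group).** Fallback: switch from addition–elimination to SN2 O‑alkylation with the phenol masked.
   - Tris‑pivaloylate 11.
   - Methanolyse the two labile enol pivalates with NaHCO3/MeOH, leaving the 7'‑OPiv.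
   - Methylate both 4‑OH groups with Me2SO4/K2CO3 in acetone.
   - Remove the pivalate with NaOMe/MeOH.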